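**Retrosynthetic overview**
- Target ⇒ Stille bond in the middle of the triene (ethynyl carbinol hydrostannated in the flask + bromodienamide of the aminocyclopentenone) and the upper amide bond (Staudinger acylation of a 2-azido enone with the dienoic acid).
- 2-Azido enone ⇒ azide opening and dehydration of the one oxirane left in an epoxy-diol ketone. That ketone ⇒ key step: radical titanocene opening of one of the two enantiotopic oxiranes of a meso bis-epoxy quinol (C6–O homolysis, new C6–H bond by H-atom transfer to the C6 radical), which fixes C4 and C5 (cis) in one event.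
- Meso bis-epoxide ⇒ double hydroxyl-directed epoxidation of a para-quinol ⇒ 1,4-quinone + ethynyl Grignard reagent.
- Dienoic acid ⇒ two Wittig olefinations on (R)-2-methylhexanal ⇐ copper-catalysed coupling of a chiral bromo-alcohol with a propyl Grignard reagent; bromodienamide ⇐ glutaconaldehyde salt.
- Rings: neither carbocycle is built (six-membered ring from the quinone, five-membered ring bought); the two oxiranes are formed together, then opened one after the other (radical first, azide second).

Assumption: 2-amino-3-hydroxycyclopent-2-en-1-one (as the free enaminone) and glutaconaldehyde potassium salt are catalogue items, and the sense of induction in step 10 is set by choosing the antipode of the menthyl-derived titanocene.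

**Step 1**
Reactants: 1 (S)-3-bromo-2-methylpropan-1-ol; 2 n-propylmagnesium chloride
Product: 3 (R)-2-methylhexan-1-ol
Conditions: 2 (2.5 equiv), Li2CuCl4 (3 mol%), THF, −78 → 0 °C; then 1 M HCl
Reagents that add atoms: none
Why: Kochi-type copper-catalysed sp3–sp3 coupling of the primary bromide (the first equivalent of Grignard reagent only forms the alkoxide); the stereocentre does not react and its descriptor changes from S to R only because the CIP priorities change.

**Step 2**
Reactants: 3 (R)-2-methylhexan-1-ol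
Product: 5 (2E,4R)-2,4-dimethyloct-2-enal, via (R)-2-methylhexanal 4 (not isolated)
Conditions: TEMPO (10 mol%), PhI(OAc)2 (1.1 equiv), CH2Cl2, rt; then Ph3P=C(CH3)CHO (1.3 equiv), toluene, 80 °C
Reagents that add atoms: 2-(triphenylphosphoranylidene)propanal, CC(C=O)=P(c1ccccc1)(c1ccccc1)c1ccccc1
Why: oxoammonium oxidation stops at the aldehyde without epimerising the α-stereocentre, and the Wittig reaction of the formyl-stabilised ylide gives the (E)-enal.

**Step 3**
Reactants: 5 (2E,4R)-2,4-dimethyloct-2-enal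
Product: 6 ethyl (2E,4E,6R)-2,4,6-trimethyldeca-2,4-dienoate
Conditions: Ph3P=C(CH3)CO2Et (1.5 equiv), toluene, 90 °C
Reagents that add atoms: ethyl 2-(triphenylphosphoranylidene)propanoate, CCOC(=O)C(C)=P(c1ccccc1)(c1ccccc1)c1ccccc1
Why: Wittig olefination with an ester-stabilised ylide is E-selective and runs under neutral conditions that leave the allylic stereocentre alone.

**Step 4**
Reactants: 6 ethyl (2E,4E,6R)-2,4,6-trimethyldeca-2,4-dienoate
Product: 7 (2E,4E,6R)-2,4,6-trimethyldeca-2,4-dienoic acid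
Conditions: LiOH·H2O (3 equiv), THF/MeOH/H2O, 40 °C; then 1 M HCl
Reagents that add atoms: lithium hydroxide, [Li+].[OH-]
Why: plain ester saponification; the diene geometry and the remote stereocentre are not affected.

**Step 5**
Reactants: 8 glutaconaldehyde potassium salt
Product: 9 (2E,4E)-5-bromopenta-2,4-dienal
Conditions: Ph3PBr2 (1.1 equiv), CH2Cl2, −20 °C → rt
Reagents that add atoms: dibromotriphenylphosphorane, BrP(Br)(c1ccccc1)(c1ccccc1)c1ccccc1
Why: the enolate oxygen is activated as an oxyphosphonium and replaced by bromide through addition–elimination (a vinylogous acid bromide formation), and the conjugated product settles as the E,E isomer.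

**Step 6**
Reactants: 9 (2E,4E)-5-bromopenta-2,4-dienal
Product: 10 (2E,4E)-5-bromopenta-2,4-dienoic acid
Conditions: NaClO2, NaH2PO4, 2-methylbut-2-ene, t-BuOH/H2O, 0 °C → rt
Reagents that add atoms: sodium chlorite, [Na+].[O-]Cl=O
Why: Pinnick oxidation converts the enal into the acid without touching the bromodiene.

**Step 7**
Reactants: 10 (2E,4E)-5-bromopenta-2,4-dienoic acid; 11 2-amino-3-hydroxycyclopent-2-en-1-one
Product: 13 (2E,4E)-5-bromo-N-(2-hydroxy-5-oxocyclopent-1-en-1-yl)penta-2,4-dienamide, via bromodienoyl chloride 12 (not isolated)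
Conditions: (COCl)2, DMF (cat.), CH2Cl2, 0 °C; then 11, pyridine, THF, 0 °C → rt
Reagents that add atoms: none
Why: N-acylation of the enaminone nitrogen by the acid chloride; any enol ester formed on oxygen is cleaved on aqueous work-up.

**Step 8**
Reactants: 14 p-benzoquinone; 15 ethynylmagnesium bromide
Product: 16 4-ethynyl-4-hydroxycyclohexa-2,5-dien-1-one
Conditions: 15 (1.0 equiv) added to 14 (1.5 equiv), THF, −78 °C; then pH 7 buffer
Reagents that add atoms: none
Why: 1,2-addition of the alkynyl Grignard reagent to one quinone carbonyl gives the para-quinol; C4 carries two identical ring arms, so no stereocentre is created yet.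

**Step 9**
Reactants: 16 4-ethynyl-4-hydroxycyclohexa-2,5-dien-1-one
Product: 17 meso-(2R,3S,4s,5R,6S)-4-ethynyl-4-hydroxy-2,3:5,6-diepoxycyclohexan-1-one
Conditions: t-BuOOH (2.5 equiv), PhCH2NMe3OH (10 mol%), THF, 0 °C
Reagents that add atoms: tert-butyl hydroperoxide, CC(C)(C)OO
Why: double Weitz–Scheffer nucleophilic epoxidation in which the tertiary hydroxyl hydrogen-bonds and delivers each peroxide anion to its own face, so both oxiranes end up cis to OH and the product is meso.

**Step 10 (key step)**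
Reactants: 17 meso-(2R,3S,4s,5R,6S)-4-ethynyl-4-hydroxy-2,3:5,6-diepoxycyclohexan-1-one
Product: 18 (2S,3R,4S,5S)-2,3-epoxy-4-ethynyl-4,5-dihydroxycyclohexan-1-one
Conditions: (C5H4-menthyl)2TiCl2 (10 mol%), Mn dust (0.6 equiv), 2,4,6-collidine·HCl (1.2 equiv), 1,4-cyclohexadiene (5 equiv), THF, −20 °C
Reagents that add atoms: none
Why: Proposed new method: trivalent titanium (made from the dichloride and Mn) binds the ketone and oxirane oxygens, and one-electron transfer breaks the C–O bond alpha to the carbonyl to give a β-titanoxy α-keto radical at C6 that takes a hydrogen atom from 1,4-cyclohexadiene (collidinium chloride releases the alkoxide and returns the dichloride); C5 keeps its oxygen with retention so the 4,5-diol is cis, and the chiral menthyl-cyclopentadienyl pocket has to choose between the two mirror-related C–O bonds of the meso substrate, which sets C4 and C5 together; the closest known reactions are the Cp2TiCl reduction of α,β-epoxy ketones to β-hydroxy ketones and the enantioselective titanocene-catalysed reductive opening of meso-epoxides.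

**Step 11**
Reactants: 18 (2S,3R,4S,5S)-2,3-epoxy-4-ethynyl-4,5-dihydroxycyclohexan-1-one
Product: 20 (4S,5S)-2-azido-4-ethynyl-4,5-dihydroxycyclohex-2-en-1-one, via azidohydrin 19 (not isolated)
Conditions: NaN3 (1.5 equiv), NH4Cl (1.5 equiv), MeOH/H2O, rt → 40 °C
Reagents that add atoms: sodium azide, [Na+].[N-]=[N+]=[N-]
Why: azide opens the remaining α,β-epoxy ketone by SN2 at the carbonyl-activated C2 (C3 is shielded by the quaternary C4), and the β-hydroxy ketone then loses water by E1cB through the acidic C2–H to give the 2-azido enone, leaving C4 and C5 untouched.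

**Step 12**
Reactants: 20 (4S,5S)-2-azido-4-ethynyl-4,5-dihydroxycyclohex-2-en-1-one; 7 (2E,4E,6R)-2,4,6-trimethyldeca-2,4-dienoic acid
Product: 23 (2E,4E,6R)-N-[(3S,4S)-3-ethynyl-3,4-dihydroxy-6-oxocyclohex-1-en-1-yl]-2,4,6-trimethyldeca-2,4-dienamide, via dienoyl chloride 21 (not isolated), via iminophosphorane 22 (not isolated)
Conditions: 7, (COCl)2, DMF (cat.), CH2Cl2, 0 °C; separately 20, PMe3 (1.05 equiv), THF, 0 °C; combine at −40 °C → rt; then H2O
Reagents that add atoms: none
Why: the Staudinger reaction gives the N-vinyl iminophosphorane, whose nitrogen is acylated by the acid chloride faster than either hydroxyl, and hydrolysis of the P–N bond releases the enamide (Staudinger–Vilarrasa-type amidation) with no amine base present that could deprotonate the dienoyl chloride.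

**Step 13**
Reactants: 23 (2E,4E,6R)-N-[(3S,4S)-3-ethynyl-3,4-dihydroxy-6-oxocyclohex-1-en-1-yl]-2,4,6-trimethyldeca-2,4-dienamide; 13 (2E,4E)-5-bromo-N-(2-hydroxy-5-oxocyclopent-1-en-1-yl)penta-2,4-dienamide
Product: 25 (2E,4E,6R)-N-[(3R,4S)-3,4-dihydroxy-3-{(1E,3E,5E)-7-[(2-hydroxy-5-oxocyclopent-1-en-1-yl)amino]-7-oxohepta-1,3,5-trien-1-yl}-6-oxocyclohex-1-en-1-yl]-2,4,6-trimethyldeca-2,4-dienamide, via vinylstannane 24 (not isolated)
Conditions: Bu3SnH (1.1 equiv), PdCl2(PPh3)2 (2 mol%), THF, 0 °C; then 13, Pd2(dba)3 (5 mol%), AsPh3 (20 mol%), DMF, rt, dark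
Reagents that add atoms: none
Why: palladium-catalysed syn-hydrostannation of the terminal alkyne places tin on the distal carbon of the hindered propargylic carbinol to give the (E)-vinylstannane, and Stille coupling with the (E,E)-bromodiene retains geometry on both partners to give the all-E triene.

**Compound list**
1 | (S)-3-bromo-2-methylpropan-1-ol | OC[C@H](C)CBr | starting material
2 | n-propylmagnesium chloride | CCC[Mg]Cl | starting material
3 | (R)-2-methylhexan-1-ol | CCCC[C@@H](C)CO | intermediate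
4 | (R)-2-methylhexanal | CCCC[C@@H](C)C=O | intermediate
5 | (2E,4R)-2,4-dimethyloct-2-enal | CCCC[C@@H](C)/C=C(\C)C=O | intermediate
6 | ethyl (2E,4E,6R)-2,4,6-trimethyldeca-2,4-dienoate | CCCC[C@@H](C)/C=C(C)/C=C(\C)C(=O)OCC | intermediate
7 | (2E,4E,6R)-2,4,6-trimethyldeca-2,4-dienoic acid | CCCC[C@@H](C)/C=C(C)/C=C(\C)C(=O)O | intermediate
8 | glutaconaldehyde potassium salt (potassium (1E,3E)-5-oxopenta-1,3-dien-1-olate) | [K+].[O-]/C=C/C=C/C=O | starting material
9 | (2E,4E)-5-bromopenta-2,4-dienal | Br/C=C/C=C/C=O | intermediate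
10 | (2E,4E)-5-bromopenta-2,4-dienoic acid | Br/C=C/C=C/C(=O)O | intermediate
11 | 2-amino-3-hydroxycyclopent-2-en-1-one | NC1=C(O)CCC1=O | starting material
12 | (2E,4E)-5-bromopenta-2,4-dienoyl chloride | Br/C=C/C=C/C(=O)Cl | intermediate
13 | (2E,4E)-5-bromo-N-(2-hydroxy-5-oxocyclopent-1-en-1-yl)penta-2,4-dienamide | Br/C=C/C=C/C(=O)NC1=C(O)CCC1=O | intermediate
14 | p-benzoquinone | O=C1C=CC(=O)C=C1 | starting material
15 | ethynylmagnesium bromide | C#C[Mg]Br | starting material
16 | 4-ethynyl-4-hydroxycyclohexa-2,5-dien-1-one | O=C1C=CC(O)(C#C)C=C1 | intermediate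
17 | meso-(2R,3S,4s,5R,6S)-4-ethynyl-4-hydroxy-2,3:5,6-diepoxycyclohexan-1-one (both oxiranes cis to OH) | O=C1[C@H]2O[C@H]2[C@](O)(C#C)[C@H]3O[C@@H]13 | intermediate
18 | (2S,3R,4S,5S)-2,3-epoxy-4-ethynyl-4,5-dihydroxycyclohexan-1-one (oxirane and both hydroxyls on one face) | O=C1[C@H]2O[C@H]2[C@](O)(C#C)[C@@H](O)C1 | intermediate
19 | (2R,3R,4S,5S)-2-azido-4-ethynyl-3,4,5-trihydroxycyclohexan-1-one | O=C1[C@H](N=[N+]=[N-])[C@@H](O)[C@](O)(C#C)[C@@H](O)C1 | intermediate
20 | (4S,5S)-2-azido-4-ethynyl-4,5-dihydroxycyclohex-2-en-1-one | [N-]=[N+]=NC1=C[C@](O)(C#C)[C@@H](O)CC1=O | intermediate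
21 | (2E,4E,6R)-2,4,6-trimethyldeca-2,4-dienoyl chloride | CCCC[C@@H](C)/C=C(C)/C=C(\C)C(=O)Cl | intermediate
22 | (4S,5S)-4-ethynyl-4,5-dihydroxy-2-[(trimethylphosphoranylidene)amino]cyclohex-2-en-1-one | CP(C)(C)=NC1=C[C@](O)(C#C)[C@@H](O)CC1=O | intermediate
23 | (2E,4E,6R)-N-[(3S,4S)-3-ethynyl-3,4-dihydroxy-6-oxocyclohex-1-en-1-yl]-2,4,6-trimethyldeca-2,4-dienamide | CCCC[C@@H](C)/C=C(C)/C=C(\C)C(=O)NC1=C[C@](O)(C#C)[C@@H](O)CC1=O | intermediate
24 | (2E,4E,6R)-N-{(3S,4S)-3,4-dihydroxy-6-oxo-3-[(E)-2-(tributylstannyl)ethenyl]cyclohex-1-en-1-yl}-2,4,6-trimethyldeca-2,4-dienamide | CCCC[C@@H](C)/C=C(C)/C=C(\C)C(=O)NC1=C[C@](O)(/C=C/[Sn](CCCC)(CCCC)CCCC)[C@@H](O)CC1=O | intermediate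
25 | (2E,4E,6R)-N-[(3R,4S)-3,4-dihydroxy-3-{(1E,3E,5E)-7-[(2-hydroxy-5-oxocyclopent-1-en-1-yl)amino]-7-oxohepta-1,3,5-trien-1-yl}-6-oxocyclohex-1-en-1-yl]-2,4,6-trimethyldeca-2,4-dienamide (CNP0117968.2) | CCCC[C@@H](C)/C=C(C)/C=C(\C)C(=O)NC1=C[C@](O)(/C=C/C=C/C=C/C(=O)NC2=C(O)CCC2=O)[C@@H](O)CC1=O | target

**Step count and risks**

Total steps: 13. Longest linear sequence: 6 steps (14 → 25 through steps 8–13; the line 1 → 7 followed by steps 12 and 13 is also 6).

The three steps most likely to fail:

Step 10. A chiral titanocene has not been shown to choose between two enantiotopic epoxy-ketone units. Failure modes are low ee and opening of both oxiranes; the latter is limited by the substoichiometric Mn and by the fact that the minor enantiomer of 18 carries the matched oxirane and is consumed faster. Fallback, setting out from 16 and returning at 18: drop the radical desymmetrisation and set both stereocentres by an enantioselective oxa-Michael addition. Treating 16 with phenylboronic acid and a chiral amine–thiourea catalyst gives, through the boronic acid hemiester, (4S,5S)-4-ethynyl-4,5-dihydroxycyclohex-2-en-1-one 4,5-O-phenylboronate F1. Transesterification with a diol and aqueous work-up frees (4S,5S)-4-ethynyl-4,5-dihydroxycyclohex-2-en-1-one F2. Hydroxyl-directed epoxidation of the remaining enone (t-BuOOH, PhCH2NMe3OH) then gives 18. F2 made this way also serves as the reference sample for assigning the sense of induction in step 10.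

Step 11. Azide attack next to the quaternary carbinol may be slow, and the dehydration could also remove the C5 hydroxyl to give a dienone. Fallback, setting out from 18 and returning at 23: form the C–N bond by copper-catalysed cross-coupling instead of substitution and acylation. MgBr2·OEt2 opens the oxirane of 18 at C2 and the bromohydrin loses water to give (4S,5S)-2-bromo-4-ethynyl-4,5-dihydroxycyclohex-2-en-1-one F3. Acid 7 is converted with isobutyl chloroformate and N-methylmorpholine, then NH3, into (2E,4E,6R)-2,4,6-trimethyldeca-2,4-dienamide F4. Coupling of F3 with F4 (CuI, N,N'-dimethylethylenediamine, K2CO3, dioxane, 60 °C) gives 23 directly, so 20, 21 and 22 are not needed.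

Step 13. The tin hydride may reduce an enone or add with the wrong regiochemistry, and the polyene is fragile. Fallback, setting out from 23 (with 13) and returning at 25: build the triene from the alkyne without tin. Sonogashira coupling of 23 with 13 (PdCl2(PPh3)2, CuI, iPr2NH, THF) gives (2E,4E,6R)-N-[(3S,4S)-3,4-dihydroxy-3-{(3E,5E)-7-[(2-hydroxy-5-oxocyclopent-1-en-1-yl)amino]-7-oxohepta-3,5-dien-1-yn-1-yl}-6-oxocyclohex-1-en-1-yl]-2,4,6-trimethyldeca-2,4-dienamide F5. Ruthenium-catalysed trans-hydrosilylation ([Cp*Ru(MeCN)3]PF6, (EtO)3SiH) puts silicon on the alkyne carbon distal to the carbinol and gives (2E,4E,6R)-N-[(3S,4S)-3,4-dihydroxy-3-{(1Z,3E,5E)-7-[(2-hydroxy-5-oxocyclopent-1-en-1-yl)amino]-7-oxo-2-(triethoxysilyl)hepta-1,3,5-trien-1-yl}-6-oxocyclohex-1-en-1-yl]-2,4,6-trimethyldeca-2,4-dienamide F6. Protodesilylation (TBAF, CuI) with retention gives the E-alkene of 25.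

**Further compounds**
F1 | step 10 | (4S,5S)-4-ethynyl-4,5-dihydroxycyclohex-2-en-1-one 4,5-O-phenylboronate (cis-fused 2-phenyl-1,3,2-dioxaborolane) | O=C1C=C[C@@]2(C#C)OB(c3ccccc3)O[C@H]2C1
F2 | step 10 | (4S,5S)-4-ethynyl-4,5-dihydroxycyclohex-2-en-1-one | O=C1C=C[C@](O)(C#C)[C@@H](O)C1
F3 | step 11 | (4S,5S)-2-bromo-4-ethynyl-4,5-dihydroxycyclohex-2-en-1-one | BrC1=C[C@](O)(C#C)[C@@H](O)CC1=O
F4 | step 11 | (2E,4E,6R)-2,4,6-trimethyldeca-2,4-dienamide | CCCC[C@@H](C)/C=C(C)/C=C(\C)C(N)=O
F5 | step 13 | (2E,4E,6R)-N-[(3S,4S)-3,4-dihydroxy-3-{(3E,5E)-7-[(2-hydroxy-5-oxocyclopent-1-en-1-yl)amino]-7-oxohepta-3,5-dien-1-yn-1-yl}-6-oxocyclohex-1-en-1-yl]-2,4,6-trimethyldeca-2,4-dienamide | CCCC[C@@H](C)/C=C(C)/C=C(\C)C(=O)NC1=C[C@](O)(C#C/C=C/C=C/C(=O)NC2=C(O)CCC2=O)[C@@H](O)CC1=O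
F6 | step 13 | (2E,4E,6R)-N-[(3S,4S)-3,4-dihydroxy-3-{(1Z,3E,5E)-7-[(2-hydroxy-5-oxocyclopent-1-en-1-yl)amino]-7-oxo-2-(triethoxysilyl)hepta-1,3,5-trien-1-yl}-6-oxocyclohex-1-en-1-yl]-2,4,6-trimethyldeca-2,4-dienamide | CCCC[C@@H](C)/C=C(C)/C=C(\C)C(=O)NC1=C[C@](O)(/C=C(\[Si](OCC)(OCC)OCC)/C=C/C=C/C(=O)NC2=C(O)CCC2=O)[C@@H](O)CC1=O
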